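Start with the easy flask: if first end groups and second end groups did nothing but form links, one for one, a charge of 1.10 equiv would make first end groups the limiting reagent, use them up and leave a surplus of 0.100 of second end groups, and that is the zero of my scale.

| flask | first end groups | second end groups | remark | time |
|---|---|---|---|---|
| green | 0.13 M | 1.1 equiv | run made earlier |  |
| teal | 0.30 M | 1.1 equiv | run made earlier |  |
| violet | 0.20 M | 1.7 equiv | run made earlier |  |
| flask | 0.20 M | 1.10 equiv |  | 3.0 min |

- green (time / min: links / %, rings / %): 0.250: 59, 9; 0.500: 63, 12; 1.00: 68, 14; 2.00: 63, 16; 4.00: 65, 16
- teal (time / min: links / %, rings / %): 0.250: 77, 4; 0.500: 80, 6; 1.00: 80, 7; 2.00: 82, 8; 4.00: 82, 10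
- violet (time / min: links / %, rings / %): 0.333: 87, 8; 0.833: 93, 7; 1.50: 93, 5; 2.50: 94, 7; 4.00: 95, 8

(readings scatter by 1.5 percentage points)

- at 3.0 min, what has stopped the reaction, if anything has (it is still moving / the second end groups has run out first / all of the first end groups has reacted)
- how much links there is at 3.0 min, in percent of the first end groups charged
- how much rings there is at 3.0 min, in percent of the first end groups charged

- the numbers in the tables scatter by 1.5 percentage points (one standard deviation)
- the reaction counts as stopped when no species that holds the first end groups changes by six tenths of a point or more over the second half of the time

The runs stand off that zero. The green run totals 82.0% of links and rings at 1.00 min and 81.0% at 4.00 min, level within the scatter, and leaves 19.0% of its first end groups unreacted, the teal run 8.00%, while the violet run, charged with 1.7 equiv, totals 103%.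

So I add a second process, second end groups decaying by themselves, and I read the stop as second end groups falling to 0. Counting one second end group per link or ring, the fraction lost, w, is the surplus plus the fraction f left unreacted. Summing the odds of decay against reaction as first end groups fall gives w as a concentration K, over the charge, times the logarithm of the charge over what remains. Green gives 0.0227 M and teal 0.0214 M, so I carry their mean, 0.0220 M, the break-even concentration: the level of first end groups at which a second end group is as likely to decay as to react.

The asked flask's charge, 0.20 M, is the geometric mean of the green and teal charges, so I start from 0.123, and one step halfway towards the rule gives f = 0.127 and w = 0.227.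

For the third process, rings, I read their share of what has reacted: it is 0.198 in green and 0.109 in teal, and the same mean gives 0.147. My reckoning is therefore 74.5% links and 12.8% rings, with the reaction stopped at the asked time.

The forecast says the second end groups has run out first, with 75% links and 12.5% rings, holding that “second end groups are essentially gone by about 1.5 min”.

The flask gives 74.7% links, 12.7% rings and the second end groups has run out first: 0% of second end groups remains, with 13% of first end groups.

    first end groups + second end groups → rings, rate k1*[first end groups] as long as [second end groups] is above zero (k = 0.00950 s⁻¹)
    second end groups → decomposed reagent (k = 0.0250 s⁻¹)
    first end groups + second end groups → links (k = 0.870 M⁻¹ s⁻¹)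

Its decomposed reagent, 0.0452 M, is 0.226 of the first end groups charged, against my w of 0.227. I carry the break-even concentration to a neighbour charged with 0.280 equiv, the first end groups held: there the fraction left is the shortfall of the charge plus the loss, and two passes of the rule from 0.720 give 0.756, then 0.751. At 3.00 min that neighbour holds 74.6% first end groups, 16.3% links and 9.08% rings.

Readings and results stem from a simulated flask with constants of no real substance; noise was put on by code.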